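## Analysis of the target

The target 13 is 2-hydroxy-6-(13-hydroxy-2-oxotridecyl)-4-methoxybenzoic acid, C21H32O6: a single benzene ring (ring A) carrying the carboxyl group on C1, a free phenol on C2, a methyl ether on C4 and an unbranched thirteen-carbon chain on C6. In the chain C1′ is the benzylic methylene, C2′ a ketone and C13′ a primary alcohol; there is no stereocenter and no double-bond geometry, so nothing has to be controlled in space. The difficulty is regiochemical and functional: ring A is 1,2,3,5-tetrasubstituted, its two oxygens must end up different (OH beside the acid, OMe para to it), and the chain must sit on the one carbon next to the carboxyl group that bears no oxygen. The sensitive unit is the 2-(2-oxoalkyl)benzoic acid, whose carboxyl group and C2′ ketone condense to an isocoumarin under acid or heat, whose C1′ methylene enolises easily, and which as a 6-alkylsalicylic acid can lose CO2 in hot acid. The strategy rests on the ortho relationship around C1: because C2 carries oxygen, C6–H is the only C–H bond ortho to the carboxyl group in a chain-free precursor, and it is exactly the bond that must become C6–C1′. Since the new substituent is an acylmethyl group (C1′H2–C2′=O), it can be delivered as a carbene equivalent, and the resulting keto acid can be kept as the lactone between the C1 carboxyl and C2′ until the end.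

## Retrosynthetic reasoning

**13 to 10 (two O–benzyl bonds).** The C2 phenol and the C13′ alcohol of 13 are traced back to the benzyl ethers of keto acid 10. Benzyl is chosen for both because one neutral hydrogenolysis removes them together, so that neither an acid that would dehydrate the keto acid nor a second basic step is needed. The C4 oxygen stays a methyl ether throughout, so the two ring oxygens are told apart by their protecting groups from the first step. The forward reaction must cleave two benzylic C–O bonds without reducing the C2′ ketone.

**10 to 12 (lactone C–O bond).** The carboxyl group and the C2′ ketone of 10 are joined by dehydration into the enol lactone of isocoumarin 12. Compound 12 is neutral, not enolisable at C1′ and easy to purify, and it is what the key step produces of its own accord. The forward reaction is a basic hydrolysis of the lactone, in which the enolate that leaves ketonises, followed by a cold acidification.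

**12 to 4 + 9 (C6–C1′ bond and the ring O–C2′ bond).** The only C–C bond between ring A and the chain is cut, together with the lactone C–O bond. The cut is made here because it leaves acid 4, an arene that already carries the carboxyl group and both oxygens, and ylide 9, which holds all thirteen chain carbons with the ketone in place. Cutting further along the chain (C1′–C2′ or C2′–C3′) would need an arene with a pre-installed ortho carbon. In 4 the C2 benzyloxy group blocks one ortho position, so a carboxylate-directed metalation can only occur at C6. The forward reaction must cleave C6–H, transfer the acylmethylene unit of 9 to C6 to give 10 in the flask, and close the ring through hemiketal 11 to 12.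

**4 to 3 to 1 + 2 (O–benzyl bond at C2).** Acid 4 comes from the commercial salicylic acid 1. Selective benzylation of the phenol beside a free acid is impractical, so both acidic sites are benzylated with two equivalents of 2 to give ester 3, and the ester alone is then saponified.

**9 to 6 + 7 (C1′–C2′ bond), and 6 to 5 + 2.** The ylide is cut between its carbanionic carbon and the carbonyl carbon. That leads to ester 6 as acyl donor and to methylide 8, made in the flask from salt 7. Ester 6 is the doubly benzylated form of hydroxy acid 5, which supplies C2′ to C13′ with the terminal oxygen already in place; two equivalents of 2 are again consumed.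

## Alternatives that were turned down

**Alternative 1:** aryne insertion into a malonate. The disconnection removes both ortho bonds at once, C6–C1′ and C1–carboxyl. In the forward key step fluoride would trigger elimination of 3,5-dimethoxy-2-(trimethylsilyl)phenyl trifluoromethanesulfonate A2 to an aryne. The anion of dimethyl malonate A3 would add at the aryne carbon remote from the adjacent methoxy group. The aryl anion would then add to the neighbouring ester carbonyl and the four-membered ring would fragment, giving dimethyl 3,5-dimethoxyhomophthalate A1. No ring closes.
- For: two C–C bonds form in one operation, the orientation is fixed by the polarisation of the aryne, no transition metal is needed, and A3 is a bulk chemical. On the number of bonds formed and the certainty of regiochemistry it is at least as strong as the chosen route.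
- Against: A1 contains only C1′ of the chain. C2′ to C13′ would still have to be attached by hydrolysis, anhydride formation, C-acylation with an activated twelve-carbon acid and decarboxylative closure to an isocoumarin. Both ring oxygens arrive as methyl ethers, so the C2 ether needs a selective chelation-controlled cleavage. A2 itself takes several steps from a phenol.
- Comparison: the count comes to roughly a dozen steps against seven. The chosen route buys the arene with carboxyl and differentiated oxygens in place and attaches the whole chain in the C–C bond-forming step.

**Alternative 2:** biomimetic aromatisation of a triketo ester. The disconnection opens ring A at the C1–C6 bond. In the forward key step the dioxinone 6-{5-[2-(11-(benzyloxy)undecyl)-1,3-dioxolan-2-yl]-2,4-dioxopentyl}-2,2-dimethyl-4H-1,3-dioxin-4-one A5 would undergo thermal cycloreversion to an acylketene. Benzyl alcohol A7 would trap it as the triketo ester A6. A carbonate base would then drive the intramolecular aldol addition of C2 to the C7 carbonyl, and mild acid would dehydrate the adduct to the resorcylate A4.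
- For: ring and carboxyl group are built together, and because the trapping alcohol is A7 the carboxyl group emerges as a benzyl ester that leaves by neutral hydrogenolysis. This end game is gentler than a basic lactone opening and is a real advantage over the chosen route.
- Against: A4 has two free phenols, so a regioselective methylation of the C4 hydroxyl is required. The C2′ ketone must stay masked as a dioxolane through the whole polycarbonyl sequence, and the acid used for aromatisation threatens that mask. A5 needs a long linear build by two successive C-acylations with a ketal-bearing chain donor.
- Comparison: about a dozen steps, with the risk spread over several polycarbonyl intermediates. The chosen route concentrates its risk in one catalytic step and never has to distinguish two phenols.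

**Alternative 3:** Diels–Alder benzannulation. The disconnection removes the ring bonds C1–C2 and C5–C6. In the forward key step the diene 1,3-dimethoxy-1-(trimethylsilyloxy)buta-1,3-diene A9 would add on heating across the triple bond of benzyl 4-{2-[11-(benzyloxy)undecyl]-1,3-dioxolan-2-yl}but-2-ynoate A10. The nucleophilic CH2 terminus of the diene bonds to the β-carbon of the ynoate and the ketene-acetal carbon to the α-carbon. Acidic work-up expels the acetal methoxy group and removes the silyl group, giving the salicylate A8.
- For: A8 has the exact oxygen pattern of the target, with free C2 hydroxyl, C4 methyl ether and a benzyl ester. This is closer to the target than product 12 of the chosen key step, and the end game is again neutral.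
- Against: A10 is a β-alkyl ynoate and therefore a sluggish dienophile, needing prolonged heating that the hydrolytically and thermally fragile A9 tolerates poorly. Its propargylic CH2, flanked by the ketal, invites isomerisation to an allenoate. Making A10 means ketalising a β,γ-alkynyl ketone, which itself isomerises readily. The acidic aromatisation endangers the dioxolane.
- Comparison: about ten steps, with two uncertain stages (dienophile synthesis and cycloaddition). The chosen route has two fragments of two steps each and one union.

Key step: step 5

Assumption: the target is treated as the open-chain keto acid as drawn. Any ring–chain equilibrium with its cyclic hemiketal is a property of the compound; only dehydration to the enol lactone has to be prevented.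

## Route

Step 1
Reactants: 1 2-hydroxy-4-methoxybenzoic acid; 2 benzyl bromide
Product: 3 benzyl 2-(benzyloxy)-4-methoxybenzoate
Conditions: 2 (2.5 equiv in all), K2CO3 (3 equiv), DMF, 60 °C
Reagents that add atoms: benzyl bromide (second equivalent of 2), BrCc1ccccc1
Why: Carboxylate alkylation and Williamson etherification, two SN2 displacements that each consume one molecule of 2; the acid reacts at once and the hydrogen-bonded C2 phenol more slowly, so excess 2 and 60 °C are used to take both to completion.

Step 2
Reactants: 3 benzyl 2-(benzyloxy)-4-methoxybenzoate
Product: 4 2-(benzyloxy)-4-methoxybenzoic acid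
Conditions: NaOH (2 M aq), THF/MeOH, 60 °C; then 1 M HCl
Reagents that add atoms: sodium hydroxide, [Na+].[OH-]
Why: Saponification by acyl–oxygen cleavage of the benzyl ester; the aryl benzyl ether and the methyl ether are inert to hydroxide, so only the directing carboxyl group is unmasked.

Step 3
Reactants: 5 12-hydroxydodecanoic acid; 2 benzyl bromide
Product: 6 benzyl 12-(benzyloxy)dodecanoate
Conditions: NaH (2.5 equiv), THF/DMF, 0 °C; then 2 (2.5 equiv in all), Bu4NI (cat.), 0 °C → rt
Reagents that add atoms: benzyl bromide (second equivalent of 2), BrCc1ccccc1
Why: NaH forms the carboxylate–alkoxide dianion before any electrophile is present; one molecule of 2 then benzylates the alkoxide (Williamson ether synthesis) and a second converts the carboxylate into the benzyl ester by SN2 alkylation. Because the alkoxide is consumed before much ester has formed, transesterification between molecules should stay minor.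

Step 4
Reactants: 6 benzyl 12-(benzyloxy)dodecanoate; 7 trimethylsulfoxonium iodide
Product: 9 13-(benzyloxy)-1-[dimethyl(oxo)-λ6-sulfanylidene]tridecan-2-one, via dimethylsulfoxonium methylide 8 (not isolated)
Conditions: 7 (3 equiv), KOtBu (3 equiv), THF, reflux; then 6, 0 °C → rt
Reagents that add atoms: none
Why: The Corey–Chaykovsky methylide 8, made from 7 and KOtBu, attacks the ester carbonyl of 6 (nucleophilic acyl substitution), and the resulting β-keto sulfoxonium salt is deprotonated at once to the acyl-stabilised ylide 9, which is too weak a nucleophile to be acylated again. Excess methylide compensates for enolisation of 6, and the primary benzyl ether is untouched.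

Step 5
Reactants: 4 2-(benzyloxy)-4-methoxybenzoic acid; 9 13-(benzyloxy)-1-[dimethyl(oxo)-λ6-sulfanylidene]tridecan-2-one
Product: 12 8-(benzyloxy)-3-[11-(benzyloxy)undecyl]-6-methoxy-1H-isochromen-1-one, via keto acid 10 (not isolated), via cyclic hemiketal 11 (not isolated)
Conditions: [Cp*RhCl2]2 (4 mol%), AgSbF6 (16 mol%), NaOAc (1 equiv), 9 (1.5 equiv), ClCH2CH2Cl, 100 °C, Ar
Reagents that add atoms: none
Why: Chloride abstraction by AgSbF6 and exchange with acetate give a cationic Cp*Rh acetate of trivalent rhodium, which binds the carboxylate of 4 and cleaves the C6–H bond by acetate-assisted concerted metalation–deprotonation to a five-membered rhodacycle. The ylide carbon of 9 then coordinates, dimethyl sulfoxide leaves to give a rhodium α-oxo carbene, and migratory insertion of the aryl group forms the C6–C1′ bond; protonation by acetic acid releases keto acid 10 and returns the catalyst with no change of oxidation state, so no oxidant is needed. The carboxyl oxygen of 10 adds to the ketone carbon in a 6-exo-trig closure to hemiketal 11, and loss of water across C3–C4 gives the enol lactone 12. The closest known reaction type is the annulation of benzoic acids with acyl sulfoxonium ylides to 3-substituted isocoumarins under Cp* complexes of trivalent rhodium or iridium. No stereocenter remains in 12; the hemiketal carbon of 11 is transient and racemic and disappears on dehydration. The step needs site selectivity and mono-alkylation: C6–H is the only C–H bond ortho to the directing carboxylate because C2 carries the benzyloxy group, and lactonisation removes the free acid. It also needs C–H insertion to outrun O-alkylation of the carboxyl group by protonated ylide, which the acetate buffer and the fast chelation-assisted metalation are meant to secure, while the benzyl ethers, the methyl ether and the alkyl chain offer no competing directing group.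

Step 6
Reactants: 12 8-(benzyloxy)-3-[11-(benzyloxy)undecyl]-6-methoxy-1H-isochromen-1-one
Product: 10 2-(benzyloxy)-6-[13-(benzyloxy)-2-oxotridecyl]-4-methoxybenzoic acid
Conditions: KOH (2 M aq, 5 equiv), THF/EtOH, 60 °C; then 1 M HCl to pH 3, 0 °C, immediate extraction
Reagents that add atoms: potassium hydroxide, [K+].[OH-]
Why: Saponification of an enol lactone: hydroxide adds to the lactone carbonyl and expels the C2′ enolate, which ketonises, and carboxylate formation makes the opening irreversible in base. Acidification is cold and only to pH 3, so that keto acid 10, the compound already passed through in step 5, is extracted before acid can dehydrate it back to 12; both benzyl ethers are stable to base.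

Step 7
Reactants: 10 2-(benzyloxy)-6-[13-(benzyloxy)-2-oxotridecyl]-4-methoxybenzoic acid
Product: 13 2-hydroxy-6-(13-hydroxy-2-oxotridecyl)-4-methoxybenzoic acid
Conditions: H2 (1 atm), 10% Pd/C, EtOAc, rt
Reagents that add atoms: none
Why: Heterogeneous hydrogenolysis cleaves the two benzylic C–O bonds; the C2′ ketone is not conjugated to the ring and should not be reduced at 1 atm and room temperature, and the carboxyl group and methyl ether are inert. The medium is neutral and aprotic, so the freed hydroxy keto acid has no acid catalyst for dehydrative lactonisation or decarboxylation.

## Compound list

1 | 2-hydroxy-4-methoxybenzoic acid | COc1ccc(C(=O)O)c(O)c1 | starting material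
2 | benzyl bromide | BrCc1ccccc1 | starting material
3 | benzyl 2-(benzyloxy)-4-methoxybenzoate | COc1ccc(C(=O)OCc2ccccc2)c(OCc2ccccc2)c1 | intermediate
4 | 2-(benzyloxy)-4-methoxybenzoic acid | COc1ccc(C(=O)O)c(OCc2ccccc2)c1 | intermediate
5 | 12-hydroxydodecanoic acid | OCCCCCCCCCCCC(=O)O | starting material
6 | benzyl 12-(benzyloxy)dodecanoate | O=C(OCc1ccccc1)CCCCCCCCCCCOCc1ccccc1 | intermediate
7 | trimethylsulfoxonium iodide | C[S+](C)(C)=O.[I-] | starting material
8 | dimethylsulfoxonium methylide | C=S(C)(C)=O | intermediate
9 | 13-(benzyloxy)-1-[dimethyl(oxo)-λ6-sulfanylidene]tridecan-2-one | CS(C)(=O)=CC(=O)CCCCCCCCCCCOCc1ccccc1 | intermediate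
10 | 2-(benzyloxy)-6-[13-(benzyloxy)-2-oxotridecyl]-4-methoxybenzoic acid | COc1cc(OCc2ccccc2)c(C(=O)O)c(CC(=O)CCCCCCCCCCCOCc2ccccc2)c1 | intermediate
11 | 8-(benzyloxy)-3-[11-(benzyloxy)undecyl]-3-hydroxy-6-methoxy-3,4-dihydro-1H-isochromen-1-one (racemic) | COc1cc2c(c(OCc3ccccc3)c1)C(=O)OC(O)(CCCCCCCCCCCOCc1ccccc1)C2 | intermediate
12 | 8-(benzyloxy)-3-[11-(benzyloxy)undecyl]-6-methoxy-1H-isochromen-1-one | O=C1OC(CCCCCCCCCCCOCc4ccccc4)=Cc2cc(OC)cc(OCc3ccccc3)c21 | intermediate
13 | 2-hydroxy-6-(13-hydroxy-2-oxotridecyl)-4-methoxybenzoic acid | COc1cc(O)c(C(=O)O)c(CC(=O)CCCCCCCCCCCO)c1 | target

## Step count and risk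

Total step count: 7. Longest linear sequence: 5 steps (steps 1, 2, 5, 6, 7, or equally steps 3, 4, 5, 6, 7).

**Step 5 (key step).** The most likely failure is off-cycle consumption of the ylide. It can be protonated by the acid and then O-alkylate the carboxylate, or the carbene can dimerise, faster than C6–H is metalated. Metalation is slowed because the ortho benzyloxy group twists the carboxylate out of the ring plane and C6 is meta to both donor groups. Silver-assisted loss of CO2 from the electron-rich acid at 100 °C is the second process to watch. Incomplete dehydration is harmless, since 10, 11 and 12 all converge on 10 under the base of step 6.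

The fallback replaces C–H activation by anion chemistry; it sets out from 6 and comes back to the route at 10. Ester 6 would be converted with MeNHOMe·HCl and iPrMgCl (THF, –20 °C) into 12-(benzyloxy)-N-methoxy-N-methyldodecanamide F1. Purchased methyl 2-hydroxy-4-methoxy-6-methylbenzoate F2 would be benzylated (2, K2CO3, DMF) to methyl 2-(benzyloxy)-4-methoxy-6-methylbenzoate F3. Lateral lithiation of the C6 methyl group of F3 with LiN(iPr)2 in THF at –78 °C and acylation with F1 would give methyl 2-(benzyloxy)-6-[13-(benzyloxy)-2-oxotridecyl]-4-methoxybenzoate F4. Aqueous KOH under the conditions of step 6 would then hydrolyse F4, directly or by way of 12, to 10.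

**Step 6.** The risk is re-closure of the lactone by acid-catalysed dehydration during acidification and concentration. On prolonged heating in base, aldol self-condensation at the enolisable positions beside the ketone is possible. Opening may also be slow, because the lactone carbonyl is shielded and made less electrophilic by the peri benzyloxy group.

The fallback avoids isolating the protected keto acid; it sets out from 12 and comes back to the route at 13. The ring would be opened with aqueous KOH as in step 6 but not acidified. Excess hydroxide would be buffered to about pH 8 with KH2PO4, and potassium 2-(benzyloxy)-6-[13-(benzyloxy)-2-oxotridecyl]-4-methoxybenzoate F5 would be hydrogenolysed directly in aqueous ethanol over Pd(OH)2 on carbon to potassium 2-hydroxy-6-(13-hydroxy-2-oxotridecyl)-4-methoxybenzoate F6. A single cold acidification of F6 with 1 M HCl would then release 13.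

**Step 7.** The risks are over-reduction of the C2′ ketone, incomplete cleavage of the primary alkyl benzyl ether, and dehydrative ring closure of the freed hydroxy keto acid if traces of acid are present on the catalyst.

The fallback removes the benzyl groups without hydrogen and before the ring is opened; it sets out from 12 and comes back to the route at 13. BCl3 with pentamethylbenzene as cation scavenger (CH2Cl2, –78 → 0 °C) would cleave both benzyl ethers and give 8-hydroxy-3-(11-hydroxyundecyl)-6-methoxy-1H-isochromen-1-one F7. The lactone of F7 would be opened last with aqueous KOH, followed by cold acidification, to give 13.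

**Step 3.** The risk is transesterification between the alkoxide of one molecule and the benzyl ester of another (oligoester formation) if ester accumulates before the alkoxide is consumed, together with incomplete etherification.

The fallback never generates an alkoxide; it sets out from 5 and comes back to the route at 9. Fischer esterification (MeOH, cat. H2SO4, reflux) would give methyl 12-hydroxydodecanoate F8. Acid-catalysed benzylation with benzyl 2,2,2-trichloroacetimidate and catalytic TfOH (CH2Cl2/cyclohexane, rt) would give methyl 12-(benzyloxy)dodecanoate F9. F9 would then serve as the acyl donor under the conditions of step 4 to give 9.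

## Further compounds

F1 | step 5 | 12-(benzyloxy)-N-methoxy-N-methyldodecanamide | CON(C)C(=O)CCCCCCCCCCCOCc1ccccc1
F2 | step 5 | methyl 2-hydroxy-4-methoxy-6-methylbenzoate | COC(=O)c1c(O)cc(OC)cc1C
F3 | step 5 | methyl 2-(benzyloxy)-4-methoxy-6-methylbenzoate | COC(=O)c1c(OCc2ccccc2)cc(OC)cc1C
F4 | step 5 | methyl 2-(benzyloxy)-6-[13-(benzyloxy)-2-oxotridecyl]-4-methoxybenzoate | COC(=O)c1c(OCc2ccccc2)cc(OC)cc1CC(=O)CCCCCCCCCCCOCc1ccccc1
F5 | step 6 | potassium 2-(benzyloxy)-6-[13-(benzyloxy)-2-oxotridecyl]-4-methoxybenzoate | COc1cc(OCc2ccccc2)c(C(=O)[O-])c(CC(=O)CCCCCCCCCCCOCc2ccccc2)c1.[K+]
F6 | step 6 | potassium 2-hydroxy-6-(13-hydroxy-2-oxotridecyl)-4-methoxybenzoate | COc1cc(O)c(C(=O)[O-])c(CC(=O)CCCCCCCCCCCO)c1.[K+]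
F7 | step 7 | 8-hydroxy-3-(11-hydroxyundecyl)-6-methoxy-1H-isochromen-1-one | O=C1OC(CCCCCCCCCCCO)=Cc2cc(OC)cc(O)c21
F8 | step 3 | methyl 12-hydroxydodecanoate | COC(=O)CCCCCCCCCCCO
F9 | step 3 | methyl 12-(benzyloxy)dodecanoate | COC(=O)CCCCCCCCCCCOCc1ccccc1
A1 | alternative 1 | methyl 2,4-dimethoxy-6-(2-methoxy-2-oxoethyl)benzoate (dimethyl 3,5-dimethoxyhomophthalate) | COC(=O)Cc1cc(OC)cc(OC)c1C(=O)OC
A2 | alternative 1 | 3,5-dimethoxy-2-(trimethylsilyl)phenyl trifluoromethanesulfonate | COc1cc(OC)c([Si](C)(C)C)c(OS(=O)(=O)C(F)(F)F)c1
A3 | alternative 1 | dimethyl malonate | COC(=O)CC(=O)OC
A4 | alternative 2 | benzyl 6-{[2-(11-(benzyloxy)undecyl)-1,3-dioxolan-2-yl]methyl}-2,4-dihydroxybenzoate | O=C(OCc1ccccc1)c2c(O)cc(O)cc2CC3(CCCCCCCCCCCOCc4ccccc4)OCCO3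
A5 | alternative 2 | 6-{5-[2-(11-(benzyloxy)undecyl)-1,3-dioxolan-2-yl]-2,4-dioxopentyl}-2,2-dimethyl-4H-1,3-dioxin-4-one | CC1(C)OC(=O)C=C(CC(=O)CC(=O)CC2(CCCCCCCCCCCOCc3ccccc3)OCCO2)O1
A6 | alternative 2 | benzyl 8-{2-[11-(benzyloxy)undecyl]-1,3-dioxolan-2-yl}-3,5,7-trioxooctanoate | O=C(OCc1ccccc1)CC(=O)CC(=O)CC(=O)CC2(CCCCCCCCCCCOCc3ccccc3)OCCO2
A7 | alternative 2 | benzyl alcohol | OCc1ccccc1
A8 | alternative 3 | benzyl 6-{[2-(11-(benzyloxy)undecyl)-1,3-dioxolan-2-yl]methyl}-2-hydroxy-4-methoxybenzoate | O=C(OCc1ccccc1)c2c(O)cc(OC)cc2CC3(CCCCCCCCCCCOCc4ccccc4)OCCO3
A9 | alternative 3 | 1,3-dimethoxy-1-(trimethylsilyloxy)buta-1,3-diene | COC(=C)C=C(OC)O[Si](C)(C)C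
A10 | alternative 3 | benzyl 4-{2-[11-(benzyloxy)undecyl]-1,3-dioxolan-2-yl}but-2-ynoate | O=C(OCc1ccccc1)C#CCC2(CCCCCCCCCCCOCc3ccccc3)OCCO2
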